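**Assumptions (one line each)**
- In tetralin numbering the target is (1R,2S,3S), all-trans, which I take to be (−)-isolariciresinol; 4-(benzyloxy)-3-methoxybenzaldehyde is treated as commercial.
- The sense of induction of the new catalyst cannot be predicted, so the catalyst antipode that gives (1R) is chosen after a first run; both antipodes are equally accessible.

**Retrosynthetic overview**
1. Target 10 comes from the all-trans diester 9 by ester reduction; C2 and C3 of 9 are set thermodynamically (NaOMe) under control of the non-epimerisable C1.
2. 9 comes from the 1-aryl-1,2-dihydronaphthalene diester 7 by hydrogenation with concomitant O-debenzylation.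
3. 7 comes from the achiral (E,E)-bis(arylidene)succinate 6 by a new catalytic enantioselective cationic cyclisation, which forms the C1–C8a bond, the only new ring and the C1 stereocentre.
4. 6 comes from two successive Stobbe condensations of O-benzylvanillin 1 with dimethyl succinate 2.
5. Ring order: both arenes arrive intact from vanillin; the central carbocycle is the only ring made (step 5).

**Route**

Step 1
Reactants: 1, 4-(benzyloxy)-3-methoxybenzaldehyde; 2, dimethyl succinate
Product: 3, (E)-4-[4-(benzyloxy)-3-methoxyphenyl]-3-(methoxycarbonyl)but-3-enoic acid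
Conditions: NaOMe, MeOH, reflux; then aq. HCl
Reagents that add atoms: none
Why: Stobbe condensation; the paraconate lactone intermediate opens by E1cB to the half-ester with aryl trans to the conjugated ester (E).

Step 2
Reactants: 3, (E)-half-ester
Product: 4, dimethyl (E)-2-[4-(benzyloxy)-3-methoxybenzylidene]succinate
Conditions: MeI, K2CO3, DMF, rt
Reagents that add atoms: iodomethane, CI
Why: SN2 O-methylation of the carboxylate; the alkene geometry and the benzyl ether are untouched.

Step 3
Reactants: 4, dimethyl (E)-arylidenesuccinate; 1, 4-(benzyloxy)-3-methoxybenzaldehyde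
Product: 5, (2E,3E)-2,3-bis[4-(benzyloxy)-3-methoxybenzylidene]succinic acid monomethyl ester
Conditions: NaOMe, MeOH, reflux; then aq. HCl
Reagents that add atoms: none
Why: Second Stobbe condensation at the remaining enolisable CH2; lactonisation and E1cB opening again give the E-arylidene, so the E,E-diene half-ester results.

Step 4
Reactants: 5, (E,E)-half-ester
Product: 6, dimethyl (2E,3E)-2,3-bis[4-(benzyloxy)-3-methoxybenzylidene]succinate
Conditions: MeI, K2CO3, DMF, rt
Reagents that add atoms: iodomethane, CI
Why: SN2 carboxylate methylation gives the symmetric, achiral cyclisation substrate.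

Step 5
Reactants: 6, (E,E)-bis(arylidene)succinate
Product: 7, dimethyl (1R,2S)-7-(benzyloxy)-1-[4-(benzyloxy)-3-methoxyphenyl]-6-methoxy-1,2-dihydronaphthalene-2,3-dicarboxylate (1,2-trans)
Conditions: chiral confined imidodiphosphorimidate Brønsted acid (BINOL-derived IDPi, 3,3'-bis[3,5-(CF3)2C6H3], N-triflyl core; 5 mol %), CHCl3, −20 °C to rt
Reagents that add atoms: none
Why: Proposed new method: the IDPi acid O-protonates one ester of the rapidly interconverting helical diene to give a p-alkoxybenzyl/vinylogous oxocarbenium ion held in the confined chiral anion, and only one helical conformer can close; the other arene then attacks the cationic benzylic carbon at its position para to OMe (6π-type cationic closure, i.e. an intramolecular vinylogous Friedel–Crafts alkylation), which sets C1 as R, and rearomatisation plus C2 protonation gives the more stable trans diester and returns the catalyst; the closest known reactions are the racemic stoichiometric TfOH cyclisation of dibenzylidenesuccinates to trans-1-aryl-1,2-dihydronaphthalenes and confined-acid-catalysed asymmetric Nazarov cyclisations.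

Step 6
Reactants: 7, (1R,2S)-dihydronaphthalene diester
Product: 8, dimethyl (1R,2S,3RS)-7-hydroxy-1-(4-hydroxy-3-methoxyphenyl)-6-methoxy-1,2,3,4-tetrahydronaphthalene-2,3-dicarboxylate (C3-epimer mixture, 2,3-cis expected to predominate; used crude)
Conditions: H2 (3 atm), 10% Pd/C, EtOAc/MeOH, rt
Reagents that add atoms: none
Why: Heterogeneous catalytic hydrogenation saturates the conjugated C3=C4 bond and hydrogenolyses both benzyl ethers in one operation; C1 and C2 are not touched and the C3 ratio is irrelevant because of step 7.

Step 7
Reactants: 8, tetralin diester (C3 mixture)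
Product: 9, dimethyl (1R,2S,3S)-7-hydroxy-1-(4-hydroxy-3-methoxyphenyl)-6-methoxy-1,2,3,4-tetrahydronaphthalene-2,3-dicarboxylate (all-trans)
Conditions: NaOMe (6 equiv), MeOH, reflux; then AcOH quench; recrystallise (ee upgrade if needed)
Reagents that add atoms: none
Why: Base-mediated epimerisation through the ester enolates (thermodynamic control) funnels C2 and C3 to the all-equatorial trans,trans isomer, dictated by the non-enolisable C1 (same type as the α- to β-conidendrin epimerisation, which tolerates free phenols).

Step 8
Reactants: 9, all-trans diester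
Product: 10, (6S,7S,8R)-8-(4-hydroxy-3-methoxyphenyl)-6,7-bis(hydroxymethyl)-3-methoxy-5,6,7,8-tetrahydronaphthalen-2-ol (target)
Conditions: LiAlH4 (6 equiv), THF, 0 °C to reflux; Rochelle salt work-up
Reagents that add atoms: none
Why: LiAlH4 reduction of both esters to primary alcohols in the presence of the phenoxides (as in the classical conidendrin to isolariciresinol reduction); no stereocentre is involved.

**Compound list**
1 | 4-(benzyloxy)-3-methoxybenzaldehyde | COc1cc(C=O)ccc1OCc1ccccc1 | starting material
2 | dimethyl succinate | COC(=O)CCC(=O)OC | starting material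
3 | (E)-4-[4-(benzyloxy)-3-methoxyphenyl]-3-(methoxycarbonyl)but-3-enoic acid | COC(=O)/C(=C/c1ccc(OCc2ccccc2)c(OC)c1)CC(=O)O | intermediate
4 | dimethyl (E)-2-[4-(benzyloxy)-3-methoxybenzylidene]succinate | COC(=O)/C(=C/c1ccc(OCc2ccccc2)c(OC)c1)CC(=O)OC | intermediate
5 | (2E,3E)-2,3-bis[4-(benzyloxy)-3-methoxybenzylidene]succinic acid monomethyl ester | COC(=O)/C(=C/c1ccc(OCc2ccccc2)c(OC)c1)C(=C/c1ccc(OCc2ccccc2)c(OC)c1)\C(=O)O | intermediate
6 | dimethyl (2E,3E)-2,3-bis[4-(benzyloxy)-3-methoxybenzylidene]succinate | COC(=O)/C(=C/c1ccc(OCc2ccccc2)c(OC)c1)C(=C/c1ccc(OCc2ccccc2)c(OC)c1)\C(=O)OC | intermediate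
7 | dimethyl (1R,2S)-7-(benzyloxy)-1-[4-(benzyloxy)-3-methoxyphenyl]-6-methoxy-1,2-dihydronaphthalene-2,3-dicarboxylate | COc1cc([C@@H]2c3cc(OCc4ccccc4)c(OC)cc3C=C(C(=O)OC)[C@H]2C(=O)OC)ccc1OCc1ccccc1 | intermediate
8 | dimethyl (1R,2S,3RS)-7-hydroxy-1-(4-hydroxy-3-methoxyphenyl)-6-methoxy-1,2,3,4-tetrahydronaphthalene-2,3-dicarboxylate (C3 epimers) | COc1cc([C@@H]2c3cc(O)c(OC)cc3CC(C(=O)OC)[C@H]2C(=O)OC)ccc1O | intermediate
9 | dimethyl (1R,2S,3S)-7-hydroxy-1-(4-hydroxy-3-methoxyphenyl)-6-methoxy-1,2,3,4-tetrahydronaphthalene-2,3-dicarboxylate | COc1cc([C@@H]2c3cc(O)c(OC)cc3C[C@H](C(=O)OC)[C@H]2C(=O)OC)ccc1O | intermediate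
10 | (6S,7S,8R)-8-(4-hydroxy-3-methoxyphenyl)-6,7-bis(hydroxymethyl)-3-methoxy-5,6,7,8-tetrahydronaphthalen-2-ol | COc1cc([C@@H]2c3cc(O)c(OC)cc3C[C@H](CO)[C@H]2CO)ccc1O | target

**Totals**
Total step count: 8. Longest linear sequence: 8 steps (from 1 and 2).

**Three steps most likely to fail, with fallbacks**

1. Step 5 (proposed new enantioselective cyclisation). Risks: insufficient acidity or turnover, low ee, benzyl ether loss.
   Fallback (known chemistry, different order of events): set the stereochemistry before ring closure.
   - Rh/chiral-bisphosphine asymmetric hydrogenation of the Stobbe half-ester 3.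
   - Chemoselective reduction of the ester and lactonisation to the enantioenriched β-benzyl-γ-butyrolactone.
   - Lithium enolate aldol with 1 to give the trans α-(hydroxybenzyl) lactone.
   - TFA Friedel–Crafts cyclisation (substrate-controlled, all-trans) to the conidendrin-type aryltetralin lactone.
   - LiAlH4 reduction, then H2, Pd/C to give 10.

2. Step 3 (second Stobbe condensation). Risks: modest yield, E/Z mixtures.
   Fallback: make 6 by C–C coupling instead of condensation. Convert 1 to methyl (Z)-2-bromo-3-[4-(benzyloxy)-3-methoxyphenyl]acrylate (olefination, then bromination/dehydrobromination) and carry out a Ni(0)/Zn reductive homocoupling of this vinyl bromide, which proceeds with retention to give the (E,E)-diene diester 6 directly.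

3. Step 7 (thermodynamic epimerisation of the bis-phenoxide diester). Risks: incomplete equilibration, inseparable epimers.
   Fallback: set C3 kinetically instead. Reduce 7 with DIBAL-H to the dihydronaphthalene diol, then run a hydroxyl-directed homogeneous hydrogenation (Crabtree catalyst, H2, CH2Cl2). The homoallylic C2–CH2OH delivers H to its own face of C3, giving the 2,3-trans diol. Final H2, Pd/C debenzylation gives 10.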